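**Retrosynthetic overview**
- Ring B is a phloroglucinol nucleus. Its only methyl ether (C2'-OCH3) lies between the two carbon-bearing atoms C1' (bond to C3 of ring C) and C3' (C4 methylene of ring D), and the oxygens at C4' and C6' flank the single C5'-H. A 3,5-dialkyl-4-methoxy-6-methyl-2-pyrone carries exactly this O/C pattern.
- Key disconnection C5'-C6': the arene is treated as an isomer of 3-allyl-4-methoxy-6-methyl-5-prenyl-2-pyrone (lactone opening, then Claisen closure). The pyrone comes from acetylacetone by prenylation, dianion carboxylation, lactonisation, O-allylation with Claisen shift to C3, and O-methylation.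
- Ring D: the O-C(CH3)2 bond forms by acid closure of the prenyl group onto C4'-OH. The allyl group is then cut down to the C1'-CH2-CHO unit.
- The ring A-C4 bond is made with an aryllithium from protected 4-bromoresorcinol. C2 comes from an amide acetal, and ring C closes at O1-C2.
- Order of rings: pyrone, B, D, (A brought in), C. Debenzylation comes last.

Key step: step 7

Remark: the target has no stereocentre. The stereocentres of 5, 11 and 19 form racemic and disappear in the next operation. Atom labels follow isoflavone numbering: rings A and C are the chromenone, ring B carries the primed atoms, ring D is the dimethylpyran.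

Step 1
Reactants: 1 acetylacetone (pentane-2,4-dione); 2 prenyl bromide (1-bromo-3-methylbut-2-ene)
Product: 3 3-(3-methylbut-2-enyl)pentane-2,4-dione
Conditions: K2CO3, acetone, 56 °C
Reagents that add atoms: none
Why: C-alkylation of the soft potassium enolate of a β-diketone by an allylic bromide (SN2) is standard, a slight excess of 1 should hold back double alkylation, and no stereocentre arises because C3 carries two identical acetyl groups.

Step 2
Reactants: 3 3-(3-methylbut-2-enyl)pentane-2,4-dione
Product: 5 4-acetyl-7-methyl-3-oxooct-6-enoic acid, via dilithium dianion 4 (not isolated)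
Conditions: LiN(i-Pr)2 (2.2 equiv), THF, -78 to 0 °C; CO2 (gas), -78 °C; 1 M HCl, 0 °C
Reagents that add atoms: carbon dioxide, O=C=O
Why: The second equivalent of amide base removes a terminal methyl proton from the lithium enolate and the 1,3-dianion is carboxylated only at its more basic terminal carbon (γ-carboxylation of a β-diketone dianion); the two methyl groups are equivalent, so a single acid should result, with a labile racemic C4 centre.

Step 3
Reactants: 5 4-acetyl-7-methyl-3-oxooct-6-enoic acid
Product: 6 4-hydroxy-6-methyl-5-(3-methylbut-2-enyl)-2H-pyran-2-one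
Conditions: Ac2O (neat), 23 °C
Reagents that add atoms: none
Why: Acetic anhydride turns the acid into a mixed anhydride that the enol oxygen of the C5 ketone attacks (6-exo-trig lactonisation of a 3,5-dioxo acid), tautomerisation gives the 4-hydroxy-2-pyrone and erases the stereocentre, and the absence of mineral acid leaves the prenyl double bond alone.

Step 4
Reactants: 6 4-hydroxy-6-methyl-5-(3-methylbut-2-enyl)-2H-pyran-2-one; 7 allyl bromide
Product: 8 4-allyloxy-6-methyl-5-(3-methylbut-2-enyl)-2H-pyran-2-one
Conditions: K2CO3, DMF, 23 °C
Reagents that add atoms: none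
Why: Williamson-type O-alkylation of the ambident potassium pyronate takes place mainly at the C4 oxygen in a dipolar aprotic solvent, and the minor product of direct C3 allylation is the product of the next step.

Step 5
Reactants: 8 4-allyloxy-6-methyl-5-(3-methylbut-2-enyl)-2H-pyran-2-one
Product: 9 3-allyl-4-hydroxy-6-methyl-5-(3-methylbut-2-enyl)-2H-pyran-2-one
Conditions: toluene, 110 °C
Reagents that add atoms: none
Why: The thermal [3,3]-sigmatropic Claisen rearrangement of the allyl vinyl ether unit O-C4=C3 can deliver the allyl group only to C3, re-enolisation restores the 4-hydroxy-2-pyrone, and 110 °C without added acid is too mild for the C4 hydroxyl to add to either double bond.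

Step 6
Reactants: 9 3-allyl-4-hydroxy-6-methyl-5-(3-methylbut-2-enyl)-2H-pyran-2-one
Product: 10 3-allyl-4-methoxy-6-methyl-5-(3-methylbut-2-enyl)-2H-pyran-2-one
Conditions: (CH3O)2SO2, K2CO3, acetone, 56 °C
Reagents that add atoms: dimethyl sulfate, COS(=O)(=O)OC
Why: The hard electrophile alkylates the potassium pyronate at oxygen (Williamson-type etherification), under basic conditions mainly at O4 to give the 4-methoxy-2-pyrone and not the 2-methoxy-4-pyrone, while C-methylation would have to build a quaternary C3.

Step 7
Reactants: 10 3-allyl-4-methoxy-6-methyl-5-(3-methylbut-2-enyl)-2H-pyran-2-one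
Product: 12 4-allyl-5-methoxy-6-(3-methylbut-2-enyl)benzene-1,3-diol, via acyclic keto ester 11 (not isolated)
Conditions: NaOCH3 (4 equiv), degassed CH3OH, argon, sealed vessel, 140-170 °C; 1 M HCl, 0 °C
Reagents that add atoms: none
Why: Methoxide adds to the lactone carbonyl C2 of 10 and expels the C6 enolate oxygen, giving keto ester 11 with the ester and the acetyl-bearing carbon still cis on the former C3=C4 bond; its doubly activated methine is deprotonated fastest, but that dienolate can only re-form the pyrone and is a reversible resting state. The small equilibrium share of the terminal CH3 enolate attacks the ester carbonyl in a 6-(enolendo)-exo-trig Claisen (Dieckmann-type) condensation that forms C5'-C6' and closes ring B, and loss of methoxide followed by enolisation to the resorcinolate takes the product out of all equilibria. The closest known reactions are the conversion of 4-methoxy-6-methyl-2-pyrone into 5-methoxyresorcinol with NaOCH3 in hot methanol and the Claisen cyclisation of 3,5-dioxo esters to phloroglucinols. No stereocentre is formed, since the racemic methine of 11 becomes sp2. The selectivity needed is positional and the pyrone fixes it: C4-OCH3 becomes C2'-OCH3, C3 and C5 carry allyl and prenyl to C1' and C3', the lactone carbonyl becomes C6'-OH and the C6 oxygen becomes C4'-OH, and because C3 carries no hydrogen there is no ester enolate and hence no aldol alternative. Air is excluded to protect the electron-rich phenolate, and the temperature is held at the lowest value that sustains closure so that the allyl double bond does not move into conjugation.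

Step 8
Reactants: 12 4-allyl-5-methoxy-6-(3-methylbut-2-enyl)benzene-1,3-diol
Product: 13 6-allyl-5-methoxy-2,2-dimethylchroman-7-ol
Conditions: p-TsOH·H2O (10 mol %), toluene, 60 °C
Reagents that add atoms: none
Why: The acid protonates the trisubstituted prenyl double bond in the Markovnikov sense and the tertiary cation is trapped by C4'-OH, the only hydroxyl next to C3' (intramolecular hydroalkoxylation closing six-membered ring D), whereas the monosubstituted allyl group would need a secondary cation and should stay untouched at this acidity.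

Step 9
Reactants: 13 6-allyl-5-methoxy-2,2-dimethylchroman-7-ol
Product: 14 6-allyl-7-benzyloxy-5-methoxy-2,2-dimethylchroman
Conditions: BnBr, K2CO3, DMF, 23 °C
Reagents that add atoms: benzyl bromide, BrCc1ccccc1
Why: Williamson etherification of the single remaining phenol masks C6'-OH, which would otherwise compete with the ring A phenol for C2 in step 14 and lead to a 3-aroylbenzofuran.

Step 10
Reactants: 14 6-allyl-7-benzyloxy-5-methoxy-2,2-dimethylchroman
Product: 15 (7-benzyloxy-5-methoxy-2,2-dimethylchroman-6-yl)acetaldehyde
Conditions: OsO4 (2 mol %), NaIO4 (4 equiv), 2,6-lutidine, dioxane-H2O, 23 °C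
Reagents that add atoms: osmium tetroxide, O=[Os](=O)(=O)=O (transfers the oxygen); sodium periodate, [Na+].[O-]I(=O)(=O)=O (terminal oxygen source)
Why: Lemieux-Johnson cleavage (catalytic dihydroxylation, then periodate glycol fission) acts on the only C=C bond left now that the prenyl alkene is spent in ring D, and 2,6-lutidine suppresses side reactions of the sensitive arylacetaldehyde.

Step 11
Reactants: 16 4-bromoresorcinol (4-bromobenzene-1,3-diol)
Product: 17 1-bromo-2,4-bis(methoxymethoxy)benzene
Conditions: CH3OCH2Cl, i-Pr2NEt, CH2Cl2, 0 to 23 °C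
Reagents that add atoms: chloromethyl methyl ether, COCCl
Why: Both phenols are alkylated by the reactive α-chloro ether under amine base (acetal-type protection), giving ethers that tolerate n-BuLi and are removed by mild acid without touching a benzyl ether.

Step 12
Reactants: 17 1-bromo-2,4-bis(methoxymethoxy)benzene; 15 (7-benzyloxy-5-methoxy-2,2-dimethylchroman-6-yl)acetaldehyde
Product: 19 2-(7-benzyloxy-5-methoxy-2,2-dimethylchroman-6-yl)-1-[2,4-bis(methoxymethoxy)phenyl]ethanol (racemic), via aryllithium 18 (not isolated)
Conditions: n-BuLi, THF, -78 °C; then 15, -78 °C; aq. NH4Cl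
Reagents that add atoms: none
Why: Bromine-lithium exchange outruns any deprotonation at -78 °C and the aryllithium adds 1,2 to the aldehyde, so the ring A-C4 bond forms at the position fixed by the bromine and without a Friedel-Crafts acylation, which would endanger the very nucleophilic C5'-H of ring B and the benzyl ether; the carbinol centre forms racemic and is removed in step 13.

Step 13
Reactants: 19 2-(7-benzyloxy-5-methoxy-2,2-dimethylchroman-6-yl)-1-[2,4-bis(methoxymethoxy)phenyl]ethanol
Product: 20 2-(7-benzyloxy-5-methoxy-2,2-dimethylchroman-6-yl)-1-[2,4-bis(methoxymethoxy)phenyl]ethanone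
Conditions: Dess-Martin periodinane, CH2Cl2, 23 °C
Reagents that add atoms: none
Why: Dess-Martin oxidation of a secondary benzylic alcohol is fast and nearly neutral, spares the MOM and benzyl ethers and the electron-rich rings, and deletes the stereocentre.

Step 14
Reactants: 20 2-(7-benzyloxy-5-methoxy-2,2-dimethylchroman-6-yl)-1-[2,4-bis(methoxymethoxy)phenyl]ethanone
Product: 22 3-(7-benzyloxy-5-methoxy-2,2-dimethylchroman-6-yl)-7-hydroxy-4H-chromen-4-one, via enaminone 21 (not isolated)
Conditions: (CH3O)2CHN(CH3)2, toluene, 100 °C; evaporate; HCl, CH3OH, 50 °C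
Reagents that add atoms: N,N-dimethylformamide dimethyl acetal, COC(OC)N(C)C
Why: The amide acetal condenses with the doubly activated methylene of the deoxybenzoin to the enaminone (the standard one-carbon extension to isoflavones) while all phenols are masked and none can be methylated, and methanolic HCl then removes both MOM groups so that the freed ortho phenol of ring A adds to the enamine carbon and expels dimethylamine (addition-elimination closing six-membered ring C at O1-C2), with the benzyl ether keeping the C6' oxygen out of the competition.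

Step 15
Reactants: 22 3-(7-benzyloxy-5-methoxy-2,2-dimethylchroman-6-yl)-7-hydroxy-4H-chromen-4-one
Product: 23 glycyrrhizaisoflavone C
Conditions: H2 (1 atm), 10% Pd/C, EtOAc-CH3OH, 23 °C, stopped after one equivalent of H2
Reagents that add atoms: none
Why: Hydrogenolysis of the benzyl aryl ether over palladium is faster than saturation of the C2=C3 bond, which is shielded by the doubly ortho-substituted ring B, so stopping after one equivalent of hydrogen should give the target.

**Compound list**
1 | acetylacetone | CC(=O)CC(C)=O | starting material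
2 | prenyl bromide | CC(C)=CCBr | starting material
3 | 3-(3-methylbut-2-enyl)pentane-2,4-dione | CC(=O)C(CC=C(C)C)C(C)=O | intermediate
4 | dilithium 3-(3-methylbut-2-enyl)penta-1,3-diene-2,4-diolate (not isolated) | [Li+].[Li+].C=C([O-])C(CC=C(C)C)=C(C)[O-] | intermediate
5 | 4-acetyl-7-methyl-3-oxooct-6-enoic acid (racemic, enolisable) | CC(=O)C(CC=C(C)C)C(=O)CC(=O)O | intermediate
6 | 4-hydroxy-6-methyl-5-(3-methylbut-2-enyl)-2H-pyran-2-one | Cc1oc(=O)cc(O)c1CC=C(C)C | intermediate
7 | allyl bromide | C=CCBr | starting material
8 | 4-allyloxy-6-methyl-5-(3-methylbut-2-enyl)-2H-pyran-2-one | Cc1oc(=O)cc(OCC=C)c1CC=C(C)C | intermediate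
9 | 3-allyl-4-hydroxy-6-methyl-5-(3-methylbut-2-enyl)-2H-pyran-2-one | Cc1oc(=O)c(CC=C)c(O)c1CC=C(C)C | intermediate
10 | 3-allyl-4-methoxy-6-methyl-5-(3-methylbut-2-enyl)-2H-pyran-2-one | C=CCc1c(OC)c(CC=C(C)C)c(C)oc1=O | intermediate
11 | methyl (E)-2-allyl-3-methoxy-4-(3-methylbut-2-enyl)-5-oxohex-2-enoate (racemic, not isolated) | COC(=O)/C(CC=C)=C(/OC)C(CC=C(C)C)C(C)=O | intermediate
12 | 4-allyl-5-methoxy-6-(3-methylbut-2-enyl)benzene-1,3-diol | C=CCc1c(O)cc(O)c(CC=C(C)C)c1OC | intermediate
13 | 6-allyl-5-methoxy-2,2-dimethylchroman-7-ol | C=CCc1c(O)cc2c(c1OC)CCC(C)(C)O2 | intermediate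
14 | 6-allyl-7-benzyloxy-5-methoxy-2,2-dimethylchroman | C=CCc1c(OCc3ccccc3)cc2c(c1OC)CCC(C)(C)O2 | intermediate
15 | (7-benzyloxy-5-methoxy-2,2-dimethylchroman-6-yl)acetaldehyde | O=CCc1c(OCc3ccccc3)cc2c(c1OC)CCC(C)(C)O2 | intermediate
16 | 4-bromoresorcinol | Oc1ccc(Br)c(O)c1 | starting material
17 | 1-bromo-2,4-bis(methoxymethoxy)benzene | COCOc1ccc(Br)c(OCOC)c1 | intermediate
18 | 2,4-bis(methoxymethoxy)phenyllithium (not isolated) | [Li]c1ccc(OCOC)cc1OCOC | intermediate
19 | 2-(7-benzyloxy-5-methoxy-2,2-dimethylchroman-6-yl)-1-[2,4-bis(methoxymethoxy)phenyl]ethanol (racemic) | COCOc1ccc(C(O)Cc2c(OCc3ccccc3)cc3c(c2OC)CCC(C)(C)O3)c(OCOC)c1 | intermediate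
20 | 2-(7-benzyloxy-5-methoxy-2,2-dimethylchroman-6-yl)-1-[2,4-bis(methoxymethoxy)phenyl]ethanone | COCOc1ccc(C(=O)Cc2c(OCc3ccccc3)cc3c(c2OC)CCC(C)(C)O3)c(OCOC)c1 | intermediate
21 | (E)-2-(7-benzyloxy-5-methoxy-2,2-dimethylchroman-6-yl)-1-[2,4-bis(methoxymethoxy)phenyl]-3-(dimethylamino)prop-2-en-1-one (not isolated, geometry labile) | COCOc1ccc(C(=O)/C(=C/N(C)C)c2c(OCc3ccccc3)cc3c(c2OC)CCC(C)(C)O3)c(OCOC)c1 | intermediate
22 | 3-(7-benzyloxy-5-methoxy-2,2-dimethylchroman-6-yl)-7-hydroxy-4H-chromen-4-one | COc1c2c(cc(OCc3ccccc3)c1-c1coc3cc(O)ccc3c1=O)OC(C)(C)CC2 | intermediate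
23 | glycyrrhizaisoflavone C, 7-hydroxy-3-(7-hydroxy-5-methoxy-2,2-dimethylchroman-6-yl)-4H-chromen-4-one | COc1c2c(cc(O)c1-c1coc3cc(O)ccc3c1=O)OC(C)(C)CC2 | target

**Total step count:** 15
**Longest linear sequence:** 14 (steps 1-10 and 12-15; step 11 is a one-step side branch)

**Steps most likely to fail**

1. **Step 7.**
   - Risk: at the temperature that closure needs, the opened chain may rest as its unreactive dienolate. Meanwhile methoxide may cleave off the acetyl group (vinylogous retro-Claisen), or the allyl and prenyl double bonds may drift into conjugation with the ring.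
   - Fallback: ring B is taken from an existing arene, and a removable ester at C5' enforces the substitution pattern. The fallback sets out from allyl bromide 7 and comes back to the route at chromanol 13.
   - Commercial methyl 2,4,6-trihydroxybenzoate F1 is methylated at its only non-chelated hydroxyl ((CH3O)2SO2, K2CO3, acetone) to methyl 2,6-dihydroxy-4-methoxybenzoate F2.
   - Isoprene and 85% H3PO4 annulate one of the two equivalent free ring positions. The only neighbouring hydroxyl closes the ring, giving methyl 7-hydroxy-5-methoxy-2,2-dimethylchroman-8-carboxylate F3.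
   - 7 and K2CO3 in DMF give methyl 7-allyloxy-5-methoxy-2,2-dimethylchroman-8-carboxylate F4.
   - The aromatic Claisen rearrangement (N,N-diethylaniline, 190 °C) has only C6 open to it and gives methyl 6-allyl-7-hydroxy-5-methoxy-2,2-dimethylchroman-8-carboxylate F5.
   - LiI in hot pyridine dealkylates the hindered ester to 6-allyl-7-hydroxy-5-methoxy-2,2-dimethylchroman-8-carboxylic acid F6. This electron-rich salicylic acid loses CO2 on warming in dilute acid to give 13.

2. **Step 2.**
   - Risk: the second deprotonation of the hindered 3-substituted diketone may stay incomplete, so that little carbon-carbon bond formation with CO2 takes place. The β-keto acid may also lose CO2 again during isolation.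
   - Fallback: the pyrone is built by double acylation of an enol ether. It sets out from 3 and comes back at pyrone 6, and steps 2 and 3 drop out.
   - Ethanolysis of 3 (K2CO3, C2H5OH, 78 °C, retro-Claisen loss of one acetyl group) gives 6-methylhept-5-en-2-one F7.
   - (CH3)3SiCl, NaI and (C2H5)3N in CH3CN convert F7 into the more substituted silyl enol ether (Z)-trimethyl[(6-methylhepta-2,5-dien-2-yl)oxy]silane F8.
   - Malonyl dichloride in (C2H5)2O at -78 to 23 °C acylates F8 first at carbon and then at oxygen, which gives 6 directly.

3. **Step 12.**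
   - Risk: the basic aryllithium may deprotonate the readily enolised arylacetaldehyde instead of adding to it, and the aldehyde may self-condense before use.
   - Fallback: acyl substitution replaces carbonyl addition. It sets out from 15 and comes back at ketone 20, and step 13 drops out.
   - Pinnick oxidation of 15 (NaClO2, NaH2PO4, 2-methylbut-2-ene, t-BuOH-H2O) gives (7-benzyloxy-5-methoxy-2,2-dimethylchroman-6-yl)acetic acid F9.
   - Coupling with CH3ONHCH3·HCl (EDC·HCl, i-Pr2NEt, CH2Cl2) gives 2-(7-benzyloxy-5-methoxy-2,2-dimethylchroman-6-yl)-N-methoxy-N-methylacetamide F10.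
   - Aryllithium 18 adds once to F10 (Weinreb ketone synthesis) to give 20.

**Further compounds**
F1 | step 7 | methyl 2,4,6-trihydroxybenzoate | COC(=O)c1c(O)cc(O)cc1O
F2 | step 7 | methyl 2,6-dihydroxy-4-methoxybenzoate | COC(=O)c1c(O)cc(OC)cc1O
F3 | step 7 | methyl 7-hydroxy-5-methoxy-2,2-dimethylchroman-8-carboxylate | COC(=O)c1c(O)cc(OC)c2CCC(C)(C)Oc12
F4 | step 7 | methyl 7-allyloxy-5-methoxy-2,2-dimethylchroman-8-carboxylate | COC(=O)c1c(OCC=C)cc(OC)c2CCC(C)(C)Oc12
F5 | step 7 | methyl 6-allyl-7-hydroxy-5-methoxy-2,2-dimethylchroman-8-carboxylate | COC(=O)c1c(O)c(CC=C)c(OC)c2CCC(C)(C)Oc12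
F6 | step 7 | 6-allyl-7-hydroxy-5-methoxy-2,2-dimethylchroman-8-carboxylic acid | OC(=O)c1c(O)c(CC=C)c(OC)c2CCC(C)(C)Oc12
F7 | step 2 | 6-methylhept-5-en-2-one | CC(=O)CCC=C(C)C
F8 | step 2 | (Z)-trimethyl[(6-methylhepta-2,5-dien-2-yl)oxy]silane | C/C(O[Si](C)(C)C)=C/CC=C(C)C
F9 | step 12 | (7-benzyloxy-5-methoxy-2,2-dimethylchroman-6-yl)acetic acid | OC(=O)Cc1c(OCc3ccccc3)cc2c(c1OC)CCC(C)(C)O2
F10 | step 12 | 2-(7-benzyloxy-5-methoxy-2,2-dimethylchroman-6-yl)-N-methoxy-N-methylacetamide | CON(C)C(=O)Cc1c(OCc3ccccc3)cc2c(c1OC)CCC(C)(C)O2
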